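**Retrosynthetic overview**
1. Caespitol ⇐ desilylation of bromo‑oxane 18 ⇐ 6‑endo bromoetherification of prenyl carbinol 17 (oxane ring formed last; sets oxane C5–Br).
2. 17 ⇐ cross‑metathesis of allyl carbinol 15 ⇐ Felkin–Anh MeMgBr addition to α‑silyloxy ketone 13 (sets oxane C2).
3. Ring bromochloride 13 ⇐ 1,2‑bromine shift with chloride capture from trans‑diaxial bromohydrin 12 ⇐ Shi epoxide 11 of cyclohexenyl ketone 10 (sets C3′, C4′).
4. Cyclohexene ring (formed first) ⇐ catalytic asymmetric Diels–Alder of isoprene with α′‑silyloxy enone 8 (sets C1′).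
5. 8 ⇐ ethyl (R)‑2‑hydroxypent‑4‑enoate 4 ⇐ ketoreductase reduction of achiral keto ester 3 (sets oxane C3) ⇐ diethyl oxalate + allylMgBr.

Assumption: a commercial (R)‑selective ketoreductase accepts ethyl 2‑oxopent‑4‑enoate, as such enzymes accept the close analogue ethyl 2‑oxo‑4‑phenylbutanoate.

Locants: oxane C2/C3/C5 and cyclohexyl C1′/C3′/C4′ as in the name of the target.

---

**Step 1**
Reactants: 1 diethyl oxalate; 2 allylmagnesium bromide
Product: 3 ethyl 2‑oxopent‑4‑enoate
Conditions: 2 (1.0 equiv) added to 1 (1.5 equiv), THF/Et2O, −78 °C; AcOH quench at −78 °C; use at once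
Reagents that add atoms: none beyond 1 and 2
Why: Grignard mono‑acylation of an oxalate diester stops at the magnesium hemiketal at −78 °C, so the α‑keto ester is released only on quench.

**Step 2**
Reactants: 3
Product: 4 ethyl (2R)‑2‑hydroxypent‑4‑enoate
Conditions: (R)‑selective ketoreductase (KRED), NADP+ (cat.), glucose/glucose dehydrogenase, KPi buffer pH 6.5, 5% DMSO, 30 °C
Reagents that add atoms: none (hydride from NADPH only)
Why: Biocatalytic asymmetric ketone reduction: the ketoreductase delivers hydride to one prochiral face of the α‑keto ester, creating the first stereocentre (future oxane C3, R).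

**Step 3**
Reactants: 4
Product: 5 ethyl (2R)‑2‑[(tert‑butyldimethylsilyl)oxy]pent‑4‑enoate
Conditions: TBSCl, imidazole, DMF, rt
Reagents that add atoms: TBSCl, CC(C)(C)[Si](C)(C)Cl
Why: Standard silylation of a secondary alcohol; the TBS ether is non‑chelating (needed in step 10) and non‑nucleophilic (needed in step 12).

**Step 4**
Reactants: 5
Product: 6 (2R)‑2‑[(tert‑butyldimethylsilyl)oxy]‑N‑methoxy‑N‑methylpent‑4‑enamide
Conditions: MeNHOMe·HCl, i‑PrMgCl, THF, −20 → 0 °C
Reagents that add atoms: N,O‑dimethylhydroxylamine hydrochloride, CNOC.Cl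
Why: Weinreb amide formation by magnesium‑amide aminolysis of the ester, which does not epimerise α‑silyloxy esters at low temperature.

**Step 5**
Reactants: 6; 7 vinylmagnesium bromide
Product: 8 (4R)‑4‑[(tert‑butyldimethylsilyl)oxy]hepta‑1,6‑dien‑3‑one
Conditions: 7 (1.3 equiv), THF, 0 °C; inverse quench into cold 1 M HCl
Reagents that add atoms: none beyond 7
Why: Weinreb ketone synthesis: the chelated tetrahedral intermediate prevents over‑addition, and the acidic inverse quench prevents aza‑Michael addition of the released amine to the enone.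

**Step 6**
Reactants: 8; 9 isoprene
Product: 10 (2R)‑2‑[(tert‑butyldimethylsilyl)oxy]‑1‑[(1S)‑4‑methylcyclohex‑3‑en‑1‑yl]pent‑4‑en‑1‑one
Conditions: (R)‑diphenylprolinol‑derived o‑tolyl oxazaborolidinium triflimide (20 mol %; the enantiomer giving (S)‑cyclohex‑3‑enyl adducts), 9 (5 equiv), CH2Cl2, −78 → −40 °C; minor C1′ epimer removed by chromatography
Reagents that add atoms: none beyond 9
Why: Catalyst‑controlled asymmetric Diels–Alder reaction of the Lewis‑acid‑activated enone; "para" regiochemistry places the methyl 1,4 to the acyl group, and the catalyst‑exposed enone face sets C1′ (S).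

**Step 7**
Reactants: 10
Product: 11 (2R)‑2‑[(tert‑butyldimethylsilyl)oxy]‑1‑[(1R,3S,6S)‑6‑methyl‑7‑oxabicyclo[4.1.0]heptan‑3‑yl]pent‑4‑en‑1‑one (epoxide oxygen anti to the acyl group; methyl cis to it)
Conditions: D‑fructose‑derived Shi ketone (30 mol %), Oxone, K2CO3, Bu4NHSO4, MeCN/DMM/aq. borate–EDTA buffer, 0 °C
Reagents that add atoms: Oxone (potassium peroxymonosulfate), OOS(=O)(=O)[O-].[K+]
Why: Shi asymmetric epoxidation: the chiral dioxirane epoxidises only the trisubstituted ring alkene (the terminal alkene is inert) and its spiro transition state delivers oxygen to the face anti to the C1′ acyl group.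

**Step 8**
Reactants: 11
Product: 12 (2R)‑1‑[(1S,3R,4R)‑4‑bromo‑3‑hydroxy‑4‑methylcyclohexyl]‑2‑[(tert‑butyldimethylsilyl)oxy]pent‑4‑en‑1‑one (Br and OH trans‑diaxial)
Conditions: HBr (1.1 equiv, 33% in AcOH), CH2Cl2, −78 °C, 15 min; pH 7 buffer quench
Reagents that add atoms: hydrogen bromide, Br
Why: Acid‑mediated epoxide opening with inversion at the tertiary carbon, where the Markovnikov and trans‑diaxial (Fürst–Plattner) preferences coincide, giving tertiary axial C4′–Br anti to the axial C3′–OH.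

**Step 9**
Reactants: 12
Product: 13 (2R)‑1‑[(1S,3S,4S)‑3‑bromo‑4‑chloro‑4‑methylcyclohexyl]‑2‑[(tert‑butyldimethylsilyl)oxy]pent‑4‑en‑1‑one (Br and Cl trans‑diequatorial; Br cis to the side chain)
Conditions: Tf2O, 2,6‑lutidine, n‑Bu4NCl, CH2Cl2, −78 → 0 °C; then ClCH2CH2Cl, 70 °C
Reagents that add atoms: tetrabutylammonium chloride, CCCC[N+](CCCC)(CCCC)CCCC.[Cl-]
Why: Neighbouring‑group participation: the antiperiplanar C4′–Br displaces the triflate to give a bromonium ion on the face cis to the side chain, and chloride opens it anti at the tertiary carbon; any diaxial 4‑bromo‑3‑chloro isomer from attack at the secondary carbon is converted to the same product on heating by the diaxial→diequatorial (dyotropic) dihalide rearrangement.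

**Step 10**
Reactants: 13; 14 methylmagnesium bromide
Product: 15 (2R,3R)‑2‑[(1S,3S,4S)‑3‑bromo‑4‑chloro‑4‑methylcyclohexyl]‑3‑[(tert‑butyldimethylsilyl)oxy]hex‑5‑en‑2‑ol
Conditions: 14 (1.5 equiv), THF, −78 °C; cold NH4Cl quench
Reagents that add atoms: none beyond 14
Why: Non‑chelation (polar Felkin–Anh) Grignard addition anti to the bulky α‑OTBS group gives the (2R,3R) "like" tertiary carbinol (future oxane C2); the unactivated alkyl halides are inert to MeMgBr at −78 °C.

**Step 11**
Reactants: 15; 16 2‑methylbut‑2‑ene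
Product: 17 (2R,3R)‑2‑[(1S,3S,4S)‑3‑bromo‑4‑chloro‑4‑methylcyclohexyl]‑3‑[(tert‑butyldimethylsilyl)oxy]‑6‑methylhept‑5‑en‑2‑ol
Conditions: Grubbs II (5 mol %), 16/CH2Cl2 (1:1), 40 °C
Reagents that add atoms: none beyond 16
Why: Olefin cross‑metathesis converts the allyl group into the prenyl group under neutral conditions that tolerate the free alcohol and the halides; the prenyl alkene is introduced only now so that it could not compete in steps 7–9.

**Step 12**
Reactants: 17
Product: 18 tert‑butyl{[(2R,3R,5R)‑5‑bromo‑2‑[(1S,3S,4S)‑3‑bromo‑4‑chloro‑4‑methylcyclohexyl]‑2,6,6‑trimethyloxan‑3‑yl]oxy}dimethylsilane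
Conditions: 2,4,4,6‑tetrabromocyclohexa‑2,5‑dienone (TBCO, 1.2 equiv), MeNO2, 0 °C → rt, dark
Reagents that add atoms: TBCO, O=C1C(Br)=CC(Br)(Br)C=C1Br
Why: 6‑endo (Markovnikov) bromoetherification: the tertiary OH attacks the Me2C end of the bromonium ion anti to Br through a chair transition state with the cyclohexyl group equatorial, so Br ends up equatorial (oxane C5, R).

**Step 13**
Reactants: 18
Product: 19 caespitol, (2R,3R,5R)‑5‑bromo‑2‑[(1S,3S,4S)‑3‑bromo‑4‑chloro‑4‑methylcyclohexyl]‑2,6,6‑trimethyloxan‑3‑ol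
Conditions: HF·pyridine, THF, 0 °C → rt
Reagents that add atoms: none
Why: Acidic fluoride desilylation frees the hindered axial C3–OH without exposing the tertiary chloride and secondary bromides to base.

---

**Compound list**
1 | diethyl oxalate | CCOC(=O)C(=O)OCC | starting material
2 | allylmagnesium bromide | C=CC[Mg]Br | starting material
3 | ethyl 2‑oxopent‑4‑enoate | CCOC(=O)C(=O)CC=C | intermediate
4 | ethyl (2R)‑2‑hydroxypent‑4‑enoate | CCOC(=O)[C@H](O)CC=C | intermediate
5 | ethyl (2R)‑2‑[(tert‑butyldimethylsilyl)oxy]pent‑4‑enoate | CCOC(=O)[C@H](O[Si](C)(C)C(C)(C)C)CC=C | intermediate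
6 | (2R)‑2‑[(tert‑butyldimethylsilyl)oxy]‑N‑methoxy‑N‑methylpent‑4‑enamide | CON(C)C(=O)[C@H](O[Si](C)(C)C(C)(C)C)CC=C | intermediate
7 | vinylmagnesium bromide | C=C[Mg]Br | starting material
8 | (4R)‑4‑[(tert‑butyldimethylsilyl)oxy]hepta‑1,6‑dien‑3‑one | C=CC(=O)[C@H](O[Si](C)(C)C(C)(C)C)CC=C | intermediate
9 | isoprene | C=CC(C)=C | starting material
10 | (2R)‑2‑(TBSO)‑1‑[(1S)‑4‑methylcyclohex‑3‑en‑1‑yl]pent‑4‑en‑1‑one | O=C([C@H]1CCC(C)=CC1)[C@H](O[Si](C)(C)C(C)(C)C)CC=C | intermediate
11 | (2R)‑2‑(TBSO)‑1‑[(1R,3S,6S)‑6‑methyl‑7‑oxabicyclo[4.1.0]heptan‑3‑yl]pent‑4‑en‑1‑one | O=C([C@H]1CC[C@]2(C)O[C@@H]2C1)[C@H](O[Si](C)(C)C(C)(C)C)CC=C | intermediate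
12 | (2R)‑1‑[(1S,3R,4R)‑4‑bromo‑3‑hydroxy‑4‑methylcyclohexyl]‑2‑(TBSO)pent‑4‑en‑1‑one | O=C([C@H]1CC[C@@](C)(Br)[C@H](O)C1)[C@H](O[Si](C)(C)C(C)(C)C)CC=C | intermediate
13 | (2R)‑1‑[(1S,3S,4S)‑3‑bromo‑4‑chloro‑4‑methylcyclohexyl]‑2‑(TBSO)pent‑4‑en‑1‑one | O=C([C@H]1CC[C@](C)(Cl)[C@@H](Br)C1)[C@H](O[Si](C)(C)C(C)(C)C)CC=C | intermediate
14 | methylmagnesium bromide | C[Mg]Br | starting material
15 | (2R,3R)‑2‑[(1S,3S,4S)‑3‑bromo‑4‑chloro‑4‑methylcyclohexyl]‑3‑(TBSO)hex‑5‑en‑2‑ol | C[C@@](O)([C@H]1CC[C@](C)(Cl)[C@@H](Br)C1)[C@H](O[Si](C)(C)C(C)(C)C)CC=C | intermediate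
16 | 2‑methylbut‑2‑ene | CC=C(C)C | starting material
17 | (2R,3R)‑2‑[(1S,3S,4S)‑3‑bromo‑4‑chloro‑4‑methylcyclohexyl]‑3‑(TBSO)‑6‑methylhept‑5‑en‑2‑ol | C[C@@](O)([C@H]1CC[C@](C)(Cl)[C@@H](Br)C1)[C@H](O[Si](C)(C)C(C)(C)C)CC=C(C)C | intermediate
18 | tert‑butyl{[(2R,3R,5R)‑5‑bromo‑2‑[(1S,3S,4S)‑3‑bromo‑4‑chloro‑4‑methylcyclohexyl]‑2,6,6‑trimethyloxan‑3‑yl]oxy}dimethylsilane | CC1(C)O[C@](C)([C@H]2CC[C@](C)(Cl)[C@@H](Br)C2)[C@H](O[Si](C)(C)C(C)(C)C)C[C@H]1Br | intermediate
19 | caespitol | CC1(C)O[C@](C)([C@H]2CC[C@](C)(Cl)[C@@H](Br)C2)[C@H](O)C[C@H]1Br | target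

(TBSO = tert‑butyldimethylsilyloxy.)

---

**Total steps:** 13
**Longest linear sequence:** 13 (from diethyl oxalate)

**Three steps most likely to fail, with fallbacks**
1. **Step 9 (bromine shift with chloride capture).** Chloride may open the bromonium ion mainly at the secondary carbon, the thermal diaxial→diequatorial equilibrium may not lie fully on the side of 13, and elimination can compete. Fallback: drop the epoxide‑derived bromonium and bromochlorinate alkene 10 directly (N‑bromoacetamide/Et4NCl), isolate the adducts derived from the bromonium cis to the side chain, and recycle the unwanted trans‑diaxial adduct to 10 by Zn reductive elimination.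
2. **Step 12 (bromoetherification).** The 5‑exo tetrahydrofuran can compete and yields with bromonium sources are often modest. Fallback: close the ring by Hg(II) trifluoroacetate oxymercuration (reversible, Markovnikov 6‑endo), then install bromine by bromodemercuration (Br2, pyridine, retention) to give the equatorial C5–Br.
3. **Step 6 (Diels–Alder on the chiral α′‑silyloxy enone).** The catalyst may not override the substrate's own facial bias, giving poor C1′ selectivity. Fallback: remove the TBS group and run the cycloaddition on the free α′‑hydroxy enone under two‑point chelation with a matched Cu(II)–bis(oxazoline) Lewis acid, then re‑silylate to rejoin the route at 10.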